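**Retrosynthetic overview**

Numbering (geranylgeranyl order): C1 = ArCH2; ring B = C2–C3(=CH2)–C4–C5–C6–C7; ring A = C6–C7–C8–C9–C10–C11; side chain C12–C13–C14(Cl)–C15(Br)Me2; methyl groups on C7 and C11.
Feature used: in ring A the C10 bromine is equatorial and anti to the ring bond C11–C6 and the C11 methyl is axial, the pattern left when C6 opens an (E)-C10=C11 bromonium ion at C11; the ion is kept latent and enantiopure as the (10R)-bromo-(11S)-ol trifluoroacetate 18.
33 ⇒ C3 ketone 31 (methylenation, phenol release) ⇒ C2–C7 bond (ring B, formed second): a C2=C3 silyl enol ether attacks the C7 tertiary chloride; the chain comes from C5 aldehyde 22, bisphosphonate 23 (C2–C4) and aryl aldehyde 28 (C1, arene) by two Horner–Wadsworth–Emmons olefinations.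
20 ⇒ C6–C11 bond (ring A, formed first): bromonium ion from 18, captured by the C6=C7 allylsilane, which leaves the C7 methylene.
18 ⇒ geranyl acetate 1 + methyl acetoacetate 5 (dianion) + Me3SiCH2MgCl 10; two Shi epoxidations and chloride/bromide epoxide openings set C14, C10 and C11.

Key step: step 14

Assumption: the L- and D-fructose-derived Shi ketones, tetramethyl (2-oxopropane-1,3-diyl)bis(phosphonate) and 1-bromo-N,N,2-trimethylprop-1-en-1-amine are treated as purchasable reagents.

**Route**

Step 1
Reactants: 1 geranyl acetate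
Product: 2 (S)-6,7-epoxygeranyl acetate
Conditions: L-fructose-derived Shi ketone (cat.), KHSO5 (as 2KHSO5·KHSO4·K2SO4), K2CO3, Bu4NHSO4 (cat.), MeCN–CH2(OMe)2–aq. Na2B4O7/Na2EDTA buffer, 0 °C
Reagents that add atoms: potassium peroxymonosulfate [K+].[O-]S(=O)(=O)OO
Why: Shi asymmetric epoxidation; the dioxirane should attack only the electron-rich C14=C15 alkene (C10=C11 is deactivated by the allylic acetate) and the spiro transition state of the L-fructose-derived catalyst should give the (14S)-epoxide.

Step 2
Reactants: 2 (S)-6,7-epoxygeranyl acetate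
Product: 3 (S)-6,7-epoxygeraniol
Conditions: K2CO3 (cat.), MeOH, 0 °C → rt
Reagents that add atoms: none
Why: Base-catalysed transesterification of the allylic acetate with methanol; the trisubstituted epoxide is inert to carbonate.

Step 3
Reactants: 3 (S)-6,7-epoxygeraniol
Product: 4 (S)-6,7-epoxygeranyl bromide
Conditions: CBr4, PPh3, CH2Cl2, −20 → 0 °C
Reagents that add atoms: tetrabromomethane BrC(Br)(Br)Br
Why: Appel bromination of the primary allylic alcohol under neutral conditions that should leave the epoxide untouched.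

Step 4
Reactants: 5 methyl acetoacetate; 4 (S)-6,7-epoxygeranyl bromide
Product: 7 methyl (6E)-9-[(2S)-3,3-dimethyloxiran-2-yl]-7-methyl-3-oxonon-6-enoate, via acetoacetate dianion 6 (not isolated)
Conditions: 5, NaH, THF, 0 °C; n-BuLi, 0 °C; then 4, 0 °C
Reagents that add atoms: sodium hydride [Na+].[H-]; n-butyllithium [Li]CCCC (they supply only the counter-ions of 6)
Why: γ-Alkylation of the acetoacetate dianion: the more basic terminal carbanion displaces the allylic bromide by SN2, and the hindered epoxide is not opened at 0 °C.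

Step 5
Reactants: 7 epoxy β-keto ester
Product: 9 (2Z,6E)-enol triflate, via sodium enolate 8 (not isolated)
Conditions: NaH, THF, 0 °C; then PhNTf2, 0 °C → rt
Reagents that add atoms: sodium hydride [Na+].[H-] (counter-ion of 8 only); N-phenylbis(trifluoromethanesulfonimide) FC(F)(F)S(=O)(=O)N(c1ccccc1)S(=O)(=O)C(F)(F)F
Why: Enol triflate formation by O-sulfonylation of the chelated sodium enolate, which should keep the Z geometry and so place C5 trans to C8 across C6=C7.

Step 6
Reactants: 9 (2Z,6E)-enol triflate; 10 (trimethylsilyl)methylmagnesium chloride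
Product: 11 methyl (2Z,6E)-9-[(2S)-3,3-dimethyloxiran-2-yl]-7-methyl-3-[(trimethylsilyl)methyl]nona-2,6-dienoate
Conditions: Pd(PPh3)4 (cat.), THF, 0 °C → rt
Reagents that add atoms: none
Why: Kumada–Corriu coupling at zerovalent palladium with retention of alkene geometry; conjugation to the ester keeps this latent allylsilane unreactive toward the oxidant and halide reagents of steps 7–10.

Step 7
Reactants: 11 epoxy silylmethyl enoate
Product: 12 methyl (2Z,6E,10R)-10-chloro-11-hydroxy-7,11-dimethyl-3-[(trimethylsilyl)methyl]dodeca-2,6-dienoate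
Conditions: Li2CuCl4, THF, 0 °C → rt; aqueous work-up
Reagents that add atoms: dilithium tetrachlorocuprate (divalent copper) [Li+].[Li+].[Cu+2].[Cl-].[Cl-].[Cl-].[Cl-]
Why: Halohydrin formation by SN2-type epoxide opening; soft chloride should attack the less substituted carbon C14 with inversion, giving the (14R)-chloride and the C15 tertiary alcohol.

Step 8
Reactants: 12 chlorohydrin
Product: 13 methyl (2Z,6E,10R)-11-bromo-10-chloro-7,11-dimethyl-3-[(trimethylsilyl)methyl]dodeca-2,6-dienoate
Conditions: 1-bromo-N,N,2-trimethylprop-1-en-1-amine, CH2Cl2, 0 °C → rt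
Reagents that add atoms: 1-bromo-N,N,2-trimethylprop-1-en-1-amine CC(C)=C(Br)N(C)C
Why: Neutral deoxybromination of a tertiary alcohol with an α-haloenamine: the alkoxy-iminium bromide should ionise with chlorine participation and collapse at C15 without free HBr, so the C10=C11 alkene and C14 are not touched.

Step 9
Reactants: 13 chloro bromide
Product: 14 methyl (2Z,6S,7S,10R)-11-bromo-10-chloro-6,7-epoxy-7,11-dimethyl-3-[(trimethylsilyl)methyl]dodec-2-enoate
Conditions: L-fructose-derived Shi ketone (cat.), KHSO5 (as 2KHSO5·KHSO4·K2SO4), K2CO3, Bu4NHSO4 (cat.), MeCN–CH2(OMe)2–aq. Na2B4O7/Na2EDTA buffer, 0 °C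
Reagents that add atoms: potassium peroxymonosulfate [K+].[O-]S(=O)(=O)OO
Why: Shi asymmetric epoxidation; C10=C11 is the only electron-rich alkene left (the silylmethyl enoate is electron-poor) and catalyst control should give the (10S,11S)-epoxide.

Step 10
Reactants: 14 (10S,11S)-epoxide
Product: 15 methyl (2Z,6R,7S,10R)-6,11-dibromo-10-chloro-7-hydroxy-7,11-dimethyl-3-[(trimethylsilyl)methyl]dodec-2-enoate
Conditions: Li2NiBr4, THF, 0 °C → rt; aqueous work-up
Reagents that add atoms: dilithium tetrabromonickelate (divalent nickel) [Li+].[Li+].[Ni+2].[Br-].[Br-].[Br-].[Br-]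
Why: Bromohydrin formation by SN2-type epoxide opening; bromide should attack the secondary carbon C10 with inversion, giving the (10R)-bromide beside the (11S) tertiary alcohol.

Step 11
Reactants: 15 bromohydrin ester
Product: 16 (2Z,6R,7S,10R)-6,11-dibromo-10-chloro-7,11-dimethyl-3-[(trimethylsilyl)methyl]dodec-2-ene-1,7-diol
Conditions: i-Bu2AlH, CH2Cl2, −78 °C; aqueous potassium sodium tartrate work-up
Reagents that add atoms: none
Why: 1,2-Reduction of the enoate by the aluminium hydride to the (Z)-allylic alcohol, which unmasks the nucleophilic allylsilane; alkyl halides are inert at −78 °C and the aluminium alkoxide of the bromohydrin should not close to the epoxide.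

Step 12
Reactants: 16 diol
Product: 17 1-O-pivalate of 16
Conditions: t-BuCOCl, pyridine, CH2Cl2, 0 °C
Reagents that add atoms: pivaloyl chloride CC(C)(C)C(Cl)=O
Why: Selective esterification of the primary allylic alcohol with a hindered acid chloride; the tertiary alcohol does not react.

Step 13
Reactants: 17 hydroxy pivalate
Product: 18 1-O-pivalate 7-O-trifluoroacetate of 16 (acyclic key precursor)
Conditions: (CF3CO)2O, pyridine, CH2Cl2, −20 → 0 °C
Reagents that add atoms: trifluoroacetic anhydride O=C(OC(=O)C(F)(F)F)C(F)(F)F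
Why: Trifluoroacetylation of the tertiary alcohol in pyridine installs the nucleofuge without forming the alkoxide that would re-close the epoxide.

Step 14
Reactants: 18 acyclic bromo trifluoroacetate
Product: 20 [(1S,2R,3R)-3-bromo-2-[(3R)-4-bromo-3-chloro-4-methylpentyl]-2-methyl-6-methylidenecyclohexyl]methyl pivalate, via bromonium ion 19 (not isolated)
Conditions: (CF3)2CHOH (high dilution), 2,6-di-tert-butyl-4-methylpyridine, 0 °C → rt
Reagents that add atoms: none
Why: Proposed new method: in the strongly ionising, non-nucleophilic alcohol the tertiary trifluoroacetate should leave with anchimeric help from the C10 bromine (inversion at C11), giving bromonium ion 19 as one enantiomer in a medium that holds nothing able to brominate the allylsilane; C6 of the allylsilane then opens the ion at C11 anti to bromine (second inversion, net retention) and the β-silyl cation at C7 loses Me3Si to leave only the exocyclic C7 methylene. The closest known reaction types are solvolytic generation and alkene capture of bromonium ions from enantiopure bromohydrin esters in this solvent, and cation–olefin cyclisations terminated by 2-(silylmethyl)alkenes. Ring A closes 6-endo with respect to both the C6=C7 alkene and the bromonium ion (C10 and C11 both become ring atoms) through a chair transition state. C11 is fixed by the configuration of the bromohydrin ester and C10 is carried through unchanged, while C6 is set by the chair, in which the C5 arm (trans to C8 on the alkene) lies equatorial. The step needs ionisation at C11 ahead of the C15 bromide and the allylic pivalate, and attack at C11 and not at C10: the β-chlorine retards ionisation at C15, pivalate is a far poorer nucleofuge than trifluoroacetate, and opening at the tertiary bromonium carbon is also the six-membered mode. The hindered pyridine takes up acid so that the allylsilane is not protodesilylated.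

Step 15
Reactants: 20 ring A pivalate
Product: 21 ring A primary alcohol (C5–OH)
Conditions: i-Bu2AlH, CH2Cl2, −78 °C
Reagents that add atoms: none
Why: Reductive cleavage of the pivalate ester by the aluminium hydride frees the C5 alcohol without base, so the C15 bromide is not eliminated.

Step 16
Reactants: 21 ring A alcohol
Product: 22 ring A aldehyde (C5 = CHO)
Conditions: Dess–Martin periodinane, pyridine, CH2Cl2, 0 °C
Reagents that add atoms: none
Why: Dess–Martin oxidation under buffered, non-basic conditions should give the β,γ-unsaturated aldehyde without epimerisation at C6 or migration of the C7 methylene.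

Step 17
Reactants: 22 ring A aldehyde; 23 tetramethyl (2-oxopropane-1,3-diyl)bis(phosphonate)
Product: 24 (E)-enone phosphonate (C4=C5, C3 ketone, C2 phosphonate)
Conditions: 23 (excess), LiCl, i-Pr2NEt, MeCN, 0 °C → rt
Reagents that add atoms: none
Why: Horner–Wadsworth–Emmons olefination with LiCl and a tertiary amine is mild enough for the epimerisable aldehyde; excess bisphosphonate favours mono-olefination and keeps the second phosphonate for step 21.

Step 18
Reactants: 24 enone phosphonate
Product: 25 saturated β-keto phosphonate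
Conditions: [(Ph3P)CuH]6, H2O, THF–benzene, rt
Reagents that add atoms: none
Why: Conjugate reduction by the copper hydride is chemoselective for the enone and should leave the 1,1-disubstituted alkene and all carbon–halogen bonds intact.

Step 19
Reactants: 25 β-keto phosphonate
Product: 26 C7 tertiary chloride (both C7 epimers)
Conditions: Co(BF4)2·6H2O (cat.), potassium 2-[(3,5-di-tert-butyl-2-hydroxybenzylidene)amino]-2,2-diphenylacetate (cat.), TsCl, PhSiH3, t-BuOOH (cat.), EtOH, rt
Reagents that add atoms: 4-methylbenzenesulfonyl chloride Cc1ccc(cc1)S(Cl)(=O)=O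
Why: Markovnikov hydrochlorination by metal-hydride hydrogen-atom transfer: the cobalt hydride delivers H to the methylene carbon and the C7 tertiary radical abstracts chlorine from TsCl, so C7 gains its methyl group and a leaving group without a free cation (C7 configuration is irrelevant).

Step 20
Reactants: 27 3,5-dibromosalicylaldehyde
Product: 28 3,5-dibromo-2-(triisopropylsilyloxy)benzaldehyde
Conditions: i-Pr3SiCl, imidazole, DMF, rt
Reagents that add atoms: chlorotri(propan-2-yl)silane CC(C)[Si](Cl)(C(C)C)C(C)C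
Why: Silylation of the phenol gives a hindered aryl silyl ether that should survive amine bases, Lewis acid and the titanium reagent and is removable with fluoride.

Step 21
Reactants: 26 chloro β-keto phosphonate; 28 silylated aryl aldehyde
Product: 29 (E)-aryl enone (C1=C2, C3 ketone)
Conditions: LiCl, i-Pr2NEt, MeCN, rt
Reagents that add atoms: none
Why: Second Horner–Wadsworth–Emmons olefination of the β-keto phosphonate gives the (E)-aryl enone, which defines C2 as the only carbon that becomes nucleophilic in step 22.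

Step 22
Reactants: 29 aryl enone
Product: 31 trans-fused bicyclic C3 ketone, via triethylsilyl enol ether 30 (not isolated)
Conditions: Et3SiH, RhCl(PPh3)3 (cat.), benzene, 50 °C; evaporate; then TiCl4, CH2Cl2, −78 °C
Reagents that add atoms: triethylsilane CC[SiH](CC)CC (its silicon remains only in 30)
Why: Rhodium-catalysed 1,4-hydrosilylation should give the (Z)-silyl enol ether at C2=C3 regiospecifically and TiCl4 then ionises the C7 chloride for an intramolecular Lewis-acid α-tert-alkylation of the enol ether (SN1), in which C2 attacks the C7 cation through a chair anti to the axial C11 methyl, so ring B closes trans-fused with the C7 methyl axial and the C2 arylmethyl group equatorial (set by the Z enol ether and not contra-thermodynamic).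

Step 23
Reactants: 31 bicyclic ketone
Product: 32 C3 methylidene compound (silyl ether of the target)
Conditions: Cp2TiMe2, toluene–THF, 65 °C, dark
Reagents that add atoms: dimethyltitanocene C[Ti](C)(C1C=CC=C1)C1C=CC=C1
Why: Petasis methylenation is neither basic nor strongly Lewis acidic, so the hindered enolisable ketone should be methylenated without epimerisation at C2 or elimination at C15.

Step 24
Reactants: 32 silyl ether
Product: 33 CNP0262552.2 (target)
Conditions: Bu4NF, AcOH, THF, 0 °C
Reagents that add atoms: none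
Why: Fluoride desilylation of the aryl silyl ether buffered with acetic acid releases the phenol without strong acid (which could add the phenol across the C3 methylene) or strong base (which could eliminate HBr).

**Compound list**

1 | geranyl acetate, (2E)-3,7-dimethylocta-2,6-dien-1-yl acetate | CC(C)=CCC/C(C)=C/COC(C)=O | starting material
2 | (S)-6,7-epoxygeranyl acetate, (2E)-5-[(2S)-3,3-dimethyloxiran-2-yl]-3-methylpent-2-en-1-yl acetate | CC1(C)O[C@H]1CC/C(C)=C/COC(C)=O | intermediate
3 | (S)-6,7-epoxygeraniol | CC1(C)O[C@H]1CC/C(C)=C/CO | intermediate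
4 | (S)-6,7-epoxygeranyl bromide | CC1(C)O[C@H]1CC/C(C)=C/CBr | intermediate
5 | methyl acetoacetate | COC(=O)CC(C)=O | starting material
6 | methyl acetoacetate dianion (sodium lithium salt) | [Na+].[Li+].COC(=O)[CH-]C(=O)[CH2-] | intermediate
7 | methyl (6E)-9-[(2S)-3,3-dimethyloxiran-2-yl]-7-methyl-3-oxonon-6-enoate | CC1(C)O[C@H]1CC/C(C)=C/CCC(=O)CC(=O)OC | intermediate
8 | sodium (2Z)-enolate of 7 | [Na+].CC1(C)O[C@H]1CC/C(C)=C/CC/C([O-])=C/C(=O)OC | intermediate
9 | methyl (2Z,6E)-9-[(2S)-3,3-dimethyloxiran-2-yl]-7-methyl-3-(trifluoromethylsulfonyloxy)nona-2,6-dienoate | CC1(C)O[C@H]1CC/C(C)=C/CC/C(OS(=O)(=O)C(F)(F)F)=C/C(=O)OC | intermediate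
10 | (trimethylsilyl)methylmagnesium chloride | C[Si](C)(C)C[Mg]Cl | starting material
11 | methyl (2Z,6E)-9-[(2S)-3,3-dimethyloxiran-2-yl]-7-methyl-3-[(trimethylsilyl)methyl]nona-2,6-dienoate | CC1(C)O[C@H]1CC/C(C)=C/CC/C(C[Si](C)(C)C)=C/C(=O)OC | intermediate
12 | methyl (2Z,6E,10R)-10-chloro-11-hydroxy-7,11-dimethyl-3-[(trimethylsilyl)methyl]dodeca-2,6-dienoate | CC(C)(O)[C@H](Cl)CC/C(C)=C/CC/C(C[Si](C)(C)C)=C/C(=O)OC | intermediate
13 | methyl (2Z,6E,10R)-11-bromo-10-chloro-7,11-dimethyl-3-[(trimethylsilyl)methyl]dodeca-2,6-dienoate | CC(C)(Br)[C@H](Cl)CC/C(C)=C/CC/C(C[Si](C)(C)C)=C/C(=O)OC | intermediate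
14 | methyl (2Z,6S,7S,10R)-11-bromo-10-chloro-6,7-epoxy-7,11-dimethyl-3-[(trimethylsilyl)methyl]dodec-2-enoate | CC(C)(Br)[C@H](Cl)CC[C@]1(C)O[C@H]1CC/C(C[Si](C)(C)C)=C/C(=O)OC | intermediate
15 | methyl (2Z,6R,7S,10R)-6,11-dibromo-10-chloro-7-hydroxy-7,11-dimethyl-3-[(trimethylsilyl)methyl]dodec-2-enoate | CC(C)(Br)[C@H](Cl)CC[C@](C)(O)[C@H](Br)CC/C(C[Si](C)(C)C)=C/C(=O)OC | intermediate
16 | (2Z,6R,7S,10R)-6,11-dibromo-10-chloro-7,11-dimethyl-3-[(trimethylsilyl)methyl]dodec-2-ene-1,7-diol | CC(C)(Br)[C@H](Cl)CC[C@](C)(O)[C@H](Br)CC/C(C[Si](C)(C)C)=C/CO | intermediate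
17 | 1-O-pivalate of 16 (tertiary alcohol free) | CC(C)(Br)[C@H](Cl)CC[C@](C)(O)[C@H](Br)CC/C(C[Si](C)(C)C)=C/COC(=O)C(C)(C)C | intermediate
18 | 1-O-pivalate 7-O-trifluoroacetate of 16; acyclic (10R)-bromo (11S)-trifluoroacetate with (Z)-2-(trimethylsilylmethyl)alkene | FC(F)(F)C(=O)O[C@@](C)(CC[C@@H](Cl)C(C)(C)Br)[C@H](Br)CC/C(C[Si](C)(C)C)=C/COC(=O)C(C)(C)C | intermediate
19 | (10R,11R)-bromonium ion of 18, trifluoroacetate salt | CC(C)(Br)[C@H](Cl)CC[C@@]1(C)[Br+][C@@H]1CC/C(C[Si](C)(C)C)=C/COC(=O)C(C)(C)C.[O-]C(=O)C(F)(F)F | intermediate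
20 | [(1S,2R,3R)-3-bromo-2-[(3R)-4-bromo-3-chloro-4-methylpentyl]-2-methyl-6-methylidenecyclohexyl]methyl 2,2-dimethylpropanoate | CC(C)(C)C(=O)OC[C@@H]1[C@@](C)(CC[C@@H](Cl)C(C)(C)Br)[C@H](Br)CCC1=C | intermediate
21 | [(1S,2R,3R)-3-bromo-2-[(3R)-4-bromo-3-chloro-4-methylpentyl]-2-methyl-6-methylidenecyclohexyl]methanol | OC[C@@H]1[C@@](C)(CC[C@@H](Cl)C(C)(C)Br)[C@H](Br)CCC1=C | intermediate
22 | (1S,2R,3R)-3-bromo-2-[(3R)-4-bromo-3-chloro-4-methylpentyl]-2-methyl-6-methylidenecyclohexane-1-carbaldehyde | O=C[C@@H]1[C@@](C)(CC[C@@H](Cl)C(C)(C)Br)[C@H](Br)CCC1=C | intermediate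
23 | tetramethyl (2-oxopropane-1,3-diyl)bis(phosphonate) | COP(=O)(OC)CC(=O)CP(=O)(OC)OC | starting material
24 | dimethyl (3E)-2-oxo-4-(ring A)but-3-enylphosphonate; ring A as in 22 with C6, C10, C11, C14 unchanged | COP(=O)(OC)CC(=O)/C=C/[C@@H]1[C@@](C)(CC[C@@H](Cl)C(C)(C)Br)[C@H](Br)CCC1=C | intermediate
25 | dimethyl 2-oxo-4-(ring A)butylphosphonate; C4–C5 saturated, C7 methylidene retained | COP(=O)(OC)CC(=O)CC[C@@H]1[C@@](C)(CC[C@@H](Cl)C(C)(C)Br)[C@H](Br)CCC1=C | intermediate
26 | 25 with HCl added across C7=CH2 (C7–Cl and C7–CH3; both C7 epimers) | COP(=O)(OC)CC(=O)CC[C@@H]1[C@@](C)(CC[C@@H](Cl)C(C)(C)Br)[C@H](Br)CCC1(C)Cl | intermediate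
27 | 3,5-dibromo-2-hydroxybenzaldehyde | O=Cc1cc(Br)cc(Br)c1O | starting material
28 | 3,5-dibromo-2-(triisopropylsilyloxy)benzaldehyde | CC(C)[Si](Oc1c(Br)cc(Br)cc1C=O)(C(C)C)C(C)C | intermediate
29 | (1E)-1-[3,5-dibromo-2-(triisopropylsilyloxy)phenyl]-5-(ring A)pent-1-en-3-one; ring A carries the C7 chloride | CC(C)[Si](Oc1c(Br)cc(Br)cc1/C=C/C(=O)CC[C@@H]1[C@@](C)(CC[C@@H](Cl)C(C)(C)Br)[C@H](Br)CCC1(C)Cl)(C(C)C)C(C)C | intermediate
30 | (Z)-triethylsilyl enol ether of the saturated ketone (C2=C3, O–Si on C3) | CC[Si](CC)(CC)O/C(CC[C@@H]1[C@@](C)(CC[C@@H](Cl)C(C)(C)Br)[C@H](Br)CCC1(C)Cl)=C\Cc1cc(Br)cc(Br)c1O[Si](C(C)C)(C(C)C)C(C)C | intermediate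
31 | trans-decalone: target skeleton with C3 ketone and phenol as triisopropylsilyl ether (H6 α, C7–CH3 β, C2 arylmethyl equatorial) | O=C1CC[C@@H]2[C@@](C)(CC[C@@H](Cl)C(C)(C)Br)[C@H](Br)CC[C@@]2(C)[C@@H]1Cc1cc(Br)cc(Br)c1O[Si](C(C)C)(C(C)C)C(C)C | intermediate
32 | triisopropylsilyl ether of the target | C=C1CC[C@@H]2[C@@](C)(CC[C@@H](Cl)C(C)(C)Br)[C@H](Br)CC[C@@]2(C)[C@@H]1Cc1cc(Br)cc(Br)c1O[Si](C(C)C)(C(C)C)C(C)C | intermediate
33 | CNP0262552.2; (2R,6S,7S,10R,11R,14R) in the numbering of the overview | C=C1CC[C@@H]2[C@@](C)(CC[C@@H](Cl)C(C)(C)Br)[C@H](Br)CC[C@@]2(C)[C@@H]1Cc1cc(Br)cc(Br)c1O | target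

**Step count**

Total: 24 steps. Longest linear sequence: 23 steps (steps 1–19 and 21–24, from geranyl acetate).

**Three steps most likely to fail**

Step 14 (Proposed new method). Process at risk: ionisation of the C11 trifluoroacetate may be slower than protodesilylation of the allylsilane or return of trifluoroacetate, and transfer of the bromonium ion to the alkene of a second molecule would erode enantiopurity. Fallback, known chemistry only (Shi epoxidation, Lewis-acid epoxide–allylsilane cyclisation, oxidation, hydride reduction, Appel inversion): it sets out from 13 and returns at 20. Alkene 13 is epoxidised with the enantiomeric D-fructose-derived Shi ketone to the (10R,11R)-epoxide F1. Reduction with i-Bu2AlH gives the epoxy allylic alcohol F2 and pivaloylation gives the epoxy allylsilane pivalate F3. MeAlCl2 in CH2Cl2 at −78 °C opens the epoxide at C11 with C6 (inversion at C11, chair) to give the ring A alcohol F4, whose equatorial C10 hydroxyl sits where 20 has bromine. Dess–Martin oxidation gives the C10 ketone F5, LiBH(s-Bu)3 reduces it to the axial alcohol F6, and PPh3/CBr4 replaces the axial hydroxyl with inversion to give the equatorial bromide 20.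

Step 8. Process at risk: ionisation at the β-chloro tertiary carbon is slow, so loss of a proton (to the allylic chloride) or capture of the C15 cation by the C10=C11 alkene may outrun collapse with bromide. Fallback by a 1,2-chlorine shift: it sets out from 11 and returns at 13, bypassing 12. The epoxide of 11 is opened at the tertiary carbon with chloride (CeCl3·7H2O, MeCN) to the regioisomeric chlorohydrin F7 (C15–Cl, (14S)-OH). The secondary alcohol is converted at −78 °C (Tf2O, 2,6-lutidine) into the triflate F8 and Bu4NBr is added. The C15 chlorine displaces the triflate with inversion at C14 through a chloronium ion, which bromide opens at the tertiary carbon, giving the (14R)-chloride C15-bromide 13.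

Step 22. Process at risk: the C7 cation may lose a proton faster than it is captured, the HCl so formed would protonate the silyl enol ether, and halide exchange at C15 could occur under TiCl4. Fallback by radical closure: it sets out from 25 and returns at 31. Keto phosphonate 25, which still has the C7 methylene, is condensed with 28 (LiCl, i-Pr2NEt) to the aryl enone F9. Fe(acac)3 and PhSiH3 in EtOH–(CH2OH)2 at 60 °C transfer a hydrogen atom to the methylene; the C7 tertiary radical should close 6-exo on C2 from the face anti to the C11 methyl, and the benzylic radical at C1 is reduced. Brief treatment with Et3N equilibrates C2 to the equatorial epimer 31.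

**Further compounds**

F1 | step 14 | methyl (2Z,6R,7R,10R)-11-bromo-10-chloro-6,7-epoxy-7,11-dimethyl-3-[(trimethylsilyl)methyl]dodec-2-enoate | CC(C)(Br)[C@H](Cl)CC[C@@]1(C)O[C@@H]1CC/C(C[Si](C)(C)C)=C/C(=O)OC
F2 | step 14 | (2Z,6R,7R,10R)-11-bromo-10-chloro-6,7-epoxy-7,11-dimethyl-3-[(trimethylsilyl)methyl]dodec-2-en-1-ol | CC(C)(Br)[C@H](Cl)CC[C@@]1(C)O[C@@H]1CC/C(C[Si](C)(C)C)=C/CO
F3 | step 14 | 1-O-pivalate of F2 | CC(C)(Br)[C@H](Cl)CC[C@@]1(C)O[C@@H]1CC/C(C[Si](C)(C)C)=C/COC(=O)C(C)(C)C
F4 | step 14 | [(1S,2R,3R)-2-[(3R)-4-bromo-3-chloro-4-methylpentyl]-3-hydroxy-2-methyl-6-methylidenecyclohexyl]methyl pivalate (equatorial C10–OH) | CC(C)(C)C(=O)OC[C@@H]1[C@@](C)(CC[C@@H](Cl)C(C)(C)Br)[C@H](O)CCC1=C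
F5 | step 14 | C10 ketone of F4 | CC(C)(C)C(=O)OC[C@@H]1[C@@](C)(CC[C@@H](Cl)C(C)(C)Br)C(=O)CCC1=C
F6 | step 14 | C10 epimer of F4 (axial C10–OH) | CC(C)(C)C(=O)OC[C@@H]1[C@@](C)(CC[C@@H](Cl)C(C)(C)Br)[C@@H](O)CCC1=C
F7 | step 8 | methyl (2Z,6E,10S)-11-chloro-10-hydroxy-7,11-dimethyl-3-[(trimethylsilyl)methyl]dodeca-2,6-dienoate | CC(C)(Cl)[C@@H](O)CC/C(C)=C/CC/C(C[Si](C)(C)C)=C/C(=O)OC
F8 | step 8 | 10-O-trifluoromethanesulfonate of F7 | CC(C)(Cl)[C@@H](OS(=O)(=O)C(F)(F)F)CC/C(C)=C/CC/C(C[Si](C)(C)C)=C/C(=O)OC
F9 | step 22 | (1E)-1-[3,5-dibromo-2-(triisopropylsilyloxy)phenyl]-5-(ring A)pent-1-en-3-one with the C7 methylidene retained | CC(C)[Si](Oc1c(Br)cc(Br)cc1/C=C/C(=O)CC[C@@H]1[C@@](C)(CC[C@@H](Cl)C(C)(C)Br)[C@H](Br)CCC1=C)(C(C)C)C(C)C
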